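Late in a closed flask, Xp stands at what has been made minus what has since been lost, and the readings end at 110 min, well short of the 330 min asked of violet.

| flask | Xa | Xc | time |
|---|---|---|---|
| ochre | 100 mM | 1.00 mM |  |
| red | 200 mM | 1.00 mM |  |
| teal | 100 mM | 1.50 mM |  |
| violet | 100 mM | 1.00 mM | 330 min |

- ochre run (time / min: [Xp] / mM): 4.4: 2.7; 8.4: 5.6; 16: 9.6; 30: 16.1; 58: 25.8; 110: 35.1
- red run (time / min: [Xp] / mM): 4.4: 4.5; 8.4: 8.5; 16: 14.7; 30: 25.5; 58: 43.0; 110: 57.6
- teal run (time / min: [Xp] / mM): 4.4: 4.1; 8.4: 6.9; 16: 15.1; 30: 23.6; 58: 37.9; 110: 45.0

(standard deviation of a reading: 0.5 mM)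

1. how the opening rate goes with [Xa] round the charge of the ochre run: the exponent of the rate at two percent of Xa gone to Xp (one fixed amount of Xp, the same in the runs compared)
2. how the opening rate goes with [Xc] round the charge of the ochre run: the exponent of the rate at two percent of Xa gone to Xp
3. Xp in the violet run at 330 min, as a share of the Xa charged

- Overall: Xa -> Xp, with Xc as catalyst.
- Constant volume, constant temperature.
- A reading of a species includes what of it is bound.
- An order is taken over about fifteen percent of the charge, up and down.

Over its first 16 min, the ochre curve can be replaced by its mean slope, 0.600 mM min⁻¹. The charge of Xa divided by that slope gives 167 min, the feed time: the charge of Xa over its opening rate of turnover. Violet has the ochre charge and lasts 1.98 feed times. With the rate in proportion to Xa, as in a first-order decay, the share of Xa turned by 330 min is 86.2%.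

The ochre slope near 84.0 min is 0.179 mM min⁻¹. That gives a fade constant of 0.0159 min⁻¹, faster than the 0.00599 min⁻¹ of the feed.

Two extreme versions can be solved in the head. In the first, the catalyst dies at the fade constant and Xp stays. The remaining rate then adds late slope over fade constant, and violet stops near 41.7 mM. In the second, the catalyst lives and Xp is lost at the whole fade constant. Violet then keeps 13.8 mM of Xa at 330 min, and Xp trails that feed at about 8.35 mM. The second version charges the whole fade to Xp, although falling Xa may take part of it, so this reckoning counts its figure as low. This reckoning places violet between those two figures.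

The forecast gives 0.72 (0.5 to 0.9) for the exponent in Xa, 0.97 (0.75 to 1.2) for the exponent in Xc and 45% (40% to 52%) for violet, close to the first version: “That suggests the catalyst dies”.

The simulation gives 0.69 for the exponent in Xa, 0.83 for the exponent in Xc and 17.1% for violet.

    Xc + Xa ⇌ Xc.Xa, settled at all times (7.480 M⁻¹)
    Xc.Xa + Xc → Xp + 2 Xc (1080 M⁻¹ min⁻¹)
    Xa → Xp (0.003948 min⁻¹)
    Xp → J (0.009060 min⁻¹)

Violet lands between the two versions, nearer the second. Its 17.1% of Xp is far less than the 86.2% that the feed time says has turned. The passing of Xp into J is the main reason: the violet flask without it reaches 95.4%, against the 86.2% from the feed time, and that passing accounts for 94% of what is missing.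

The readings stem from a simulated flask with constants of no real substance; scatter was added.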